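## Retrosynthetic overview

1. Pieces in forward order: ring A as the symmetric acetophenone 1, the terpene ring with its stereocentre as (R)-α-phellandrene 2 (joined to give 3), ring B as benzaldehyde 4 (aldol 5, chalcone 6), target 7.
2. First disconnection: O1–C2 of ring C in 7 (retro-oxa-Michael) to the open 2',6'-dihydroxychalcone 6. In the forward sense this closure sets 2S and decides 6- versus 8-linkage.
3. Second disconnection: Cα=Cβ of 6 (retro-Claisen–Schmidt) to 3 + 4.
4. Third disconnection: aryl–C1'' of 3 (retro-Friedel–Crafts) to 1 + 2. C3 and C5 of 1 are equivalent, so only one constitution can form.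
5. Ring order: ring A, ring B and the cyclohexene are bought intact; ring C is the only ring made, and it is made last.

Assumption 1: in step 3 whichever thiourea pseudoenantiomer delivers 2S is taken; the sense is checked on the first run (dr by HPLC).

Assumption 2: commercial (R)-(−)-α-phellandrene is taken as highly enantioenriched; its ee is carried into 3.

## Route

Step 1
Reactants: 1 2',6'-dihydroxy-4'-methoxyacetophenone; 2 (R)-(−)-α-phellandrene
Product: 3 1-{2,6-dihydroxy-4-methoxy-3-[(1R,6R)-3-methyl-6-(propan-2-yl)cyclohex-2-en-1-yl]phenyl}ethan-1-one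
Conditions: p-TsOH·H2O (10 mol %), CH2Cl2, 0 °C → rt, 2 added slowly to 1 (1.5 equiv)
Reagents that add atoms: none
Why: Brønsted-acid Friedel–Crafts hydroarylation of a 1,3-diene, in which protonation of 2 at the diene terminus remote from the isopropyl group gives the tertiary/secondary piperityl allyl cation, and C3 of 1 attacks its secondary terminus anti to the neighbouring isopropyl group, so the aryl-bearing centre is set trans (1R) by the untouched centre of 2, which becomes 6R.

Step 2
Reactants: 3 1-{2,6-dihydroxy-4-methoxy-3-[(1R,6R)-3-methyl-6-(propan-2-yl)cyclohex-2-en-1-yl]phenyl}ethan-1-one; 4 benzaldehyde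
Product: 6 (2E)-1-{2,6-dihydroxy-4-methoxy-3-[(1R,6R)-3-methyl-6-(propan-2-yl)cyclohex-2-en-1-yl]phenyl}-3-phenylprop-2-en-1-one, via aldol adduct 5 (not isolated)
Conditions: KOH (60% aq., excess), EtOH, rt, 48 h, N2; then cold 1 M HCl to pH 3–4, fast extraction, crystallisation
Reagents that add atoms: none
Why: Claisen–Schmidt aldol condensation, in which the ketone enolate adds to non-enolisable 4 and E1cB loss of hydroxide from 5 gives the conjugated E-enone, which stays ring-open as its polyphenoxide in strong base; no stereocentre is formed or touched.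

Step 3
Reactants: 6 (2E)-1-{2,6-dihydroxy-4-methoxy-3-[(1R,6R)-3-methyl-6-(propan-2-yl)cyclohex-2-en-1-yl]phenyl}-3-phenylprop-2-en-1-one
Product: 7 (2S)-5-hydroxy-7-methoxy-6-[(1R,6R)-3-methyl-6-(propan-2-yl)cyclohex-2-en-1-yl]-2-phenyl-2,3-dihydro-4H-chromen-4-one (target)
Conditions: N-[3,5-bis(trifluoromethyl)phenyl]thiourea of 9-amino-9-deoxy-epi-quinine or -epi-quinidine (10 mol %, pseudoenantiomer that gives the 2S flavanone), toluene, −20 °C, 48–72 h; silica plug, then recrystallisation to raise dr
Reagents that add atoms: none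
Why: Proposed new method: a chalcone-isomerase-like asymmetric 6-endo-trig intramolecular oxa-Michael addition in which the quinuclidine nitrogen of the bifunctional catalyst deprotonates the unhindered 6'-OH (the 2'-OH next to the menthenyl group is locked in the chelate hydrogen bond to C=O and shielded, so the 6-linked and not the 8-linked flavanone forms) while the thiourea binds the enone carbonyl and the catalyst directs attack to one face of Cβ to set 2S, the closest known reaction type being the cinchona-thiourea-catalysed enantioselective cyclisation of simple 2'-hydroxychalcones to flavanones.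

## Compound list

1 | 1-(2,6-dihydroxy-4-methoxyphenyl)ethan-1-one (2',6'-dihydroxy-4'-methoxyacetophenone) | CC(=O)c1c(O)cc(OC)cc1O | starting material
2 | (5R)-2-methyl-5-(propan-2-yl)cyclohexa-1,3-diene ((R)-(−)-α-phellandrene) | CC1=CC[C@@H](C=C1)C(C)C | starting material
3 | 1-{2,6-dihydroxy-4-methoxy-3-[(1R,6R)-3-methyl-6-(propan-2-yl)cyclohex-2-en-1-yl]phenyl}ethan-1-one | COc1cc(O)c(C(C)=O)c(O)c1[C@H]1C=C(C)CC[C@@H]1C(C)C | intermediate
4 | benzaldehyde | O=Cc1ccccc1 | starting material
5 | 1-{2,6-dihydroxy-4-methoxy-3-[(1R,6R)-3-methyl-6-(propan-2-yl)cyclohex-2-en-1-yl]phenyl}-3-hydroxy-3-phenylpropan-1-one (both carbinol epimers, not isolated) | COc1cc(O)c(C(=O)CC(O)c2ccccc2)c(O)c1[C@H]1C=C(C)CC[C@@H]1C(C)C | intermediate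
6 | (2E)-1-{2,6-dihydroxy-4-methoxy-3-[(1R,6R)-3-methyl-6-(propan-2-yl)cyclohex-2-en-1-yl]phenyl}-3-phenylprop-2-en-1-one | COc1cc(O)c(C(=O)/C=C/c2ccccc2)c(O)c1[C@H]1C=C(C)CC[C@@H]1C(C)C | intermediate
7 | (2S)-5-hydroxy-7-methoxy-6-[(1R,6R)-3-methyl-6-(propan-2-yl)cyclohex-2-en-1-yl]-2-phenyl-2,3-dihydro-4H-chromen-4-one | COc1cc2c(c(O)c1[C@H]1C=C(C)CC[C@@H]1C(C)C)C(=O)C[C@@H](c1ccccc1)O2 | target

## Step count and risks

Total step count: 3. Longest linear sequence: 3 (1 or 2 → 3 → 6 → 7).

**Step 3 (most likely to fail).** The catalyst may give a poor 2S:2R ratio, or the hindered 2'-OH may close in part. The fallback sets out from 6 and comes back at 7, replacing catalyst control by separation and recycling. Chalcone 6 is closed without selectivity (NaOAc, EtOH, reflux). This gives 7 together with (2R)-5-hydroxy-7-methoxy-6-[(1R,6R)-3-methyl-6-(propan-2-yl)cyclohex-2-en-1-yl]-2-phenyl-2,3-dihydro-4H-chromen-4-one F1, the 8-linked regioisomer (2S)-5-hydroxy-7-methoxy-8-[(1R,6R)-3-methyl-6-(propan-2-yl)cyclohex-2-en-1-yl]-2-phenyl-2,3-dihydro-4H-chromen-4-one F2 and its C2 epimer (2R)-5-hydroxy-7-methoxy-8-[(1R,6R)-3-methyl-6-(propan-2-yl)cyclohex-2-en-1-yl]-2-phenyl-2,3-dihydro-4H-chromen-4-one F3. All four are diastereomers or constitutional isomers, so 7 is separated by silica chromatography (6- from 8-linked) and preparative HPLC on a cellulose carbamate phase (7 from F1). The rest is reopened to 6 with KOH/EtOH and cycled again.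

**Step 1.** Acid can isomerise 2 to achiral α-terpinene or p-cymene before the acyl-deactivated arene traps the cation, which costs yield and optical purity; double alkylation is a lesser risk. The fallback sets out from 1 and comes back at 3, replacing the diene by an allylic alcohol that ionises under a mild Lewis acid to the same allyl cation.
- (S)-(−)-Limonene F4 is hydrogenated at the isopropenyl group only (H2, RhCl(PPh3)3, benzene, rt) to (4S)-1-methyl-4-(propan-2-yl)cyclohex-1-ene F5.
- A Schenck ene reaction (O2, hν, rose bengal, MeOH) gives (4R)-1-methyl-4-(propan-2-yl)cyclohex-2-en-1-yl hydroperoxide F6.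
- PPh3 reduces it to (4R)-1-methyl-4-(propan-2-yl)cyclohex-2-en-1-ol F7 (both C1 epimers serve), isolated by distillation.
- F7 alkylates 1 (BF3·OEt2 on basic alumina, CH2Cl2, rt) to give 3. Dienes formed by proton loss are not re-protonated under these buffered conditions.

**Step 2.** The acetyl group of 3 sits between two phenoxides and beside a bulky ring, so enolisation is slow, and 6 may close to flavanone during work-up. The fallback sets out from 1 and comes back at 6, reversing the order of the two C–C bond formations. Compounds 1 and 4 are condensed first (KOH, EtOH, rt) via 1-(2,6-dihydroxy-4-methoxyphenyl)-3-hydroxy-3-phenylpropan-1-one F8 to (2E)-1-(2,6-dihydroxy-4-methoxyphenyl)-3-phenylprop-2-en-1-one F9 (pinostrobin chalcone), whose ring A is still symmetric. F9 is then alkylated with 2 (p-TsOH·H2O, CH2Cl2, 0 °C) to give 6. Material that has ring-closed under the acid (7, the 2R epimer F1, the 8-linked isomers F2 and F3) is reopened to the single chalcone 6 by a final KOH/EtOH treatment.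

## Further compounds

F1 | step 3 | (2R)-5-hydroxy-7-methoxy-6-[(1R,6R)-3-methyl-6-(propan-2-yl)cyclohex-2-en-1-yl]-2-phenyl-2,3-dihydro-4H-chromen-4-one | COc1cc2c(c(O)c1[C@H]1C=C(C)CC[C@@H]1C(C)C)C(=O)C[C@H](c1ccccc1)O2
F2 | step 3 | (2S)-5-hydroxy-7-methoxy-8-[(1R,6R)-3-methyl-6-(propan-2-yl)cyclohex-2-en-1-yl]-2-phenyl-2,3-dihydro-4H-chromen-4-one | COc1cc(O)c2C(=O)C[C@@H](c3ccccc3)Oc2c1[C@H]1C=C(C)CC[C@@H]1C(C)C
F3 | step 3 | (2R)-5-hydroxy-7-methoxy-8-[(1R,6R)-3-methyl-6-(propan-2-yl)cyclohex-2-en-1-yl]-2-phenyl-2,3-dihydro-4H-chromen-4-one | COc1cc(O)c2C(=O)C[C@H](c3ccccc3)Oc2c1[C@H]1C=C(C)CC[C@@H]1C(C)C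
F4 | step 1 | (S)-(−)-limonene (purchased) | CC1=CC[C@H](CC1)C(=C)C
F5 | step 1 | (4S)-1-methyl-4-(propan-2-yl)cyclohex-1-ene | CC1=CC[C@H](CC1)C(C)C
F6 | step 1 | (4R)-1-methyl-4-(propan-2-yl)cyclohex-2-en-1-yl hydroperoxide (C1 epimers) | CC1(OO)C=C[C@@H](C(C)C)CC1
F7 | step 1 | (4R)-1-methyl-4-(propan-2-yl)cyclohex-2-en-1-ol (C1 epimers) | CC1(O)C=C[C@@H](C(C)C)CC1
F8 | step 2 | 1-(2,6-dihydroxy-4-methoxyphenyl)-3-hydroxy-3-phenylpropan-1-one (racemic, not isolated) | COc1cc(O)c(C(=O)CC(O)c2ccccc2)c(O)c1
F9 | step 2 | (2E)-1-(2,6-dihydroxy-4-methoxyphenyl)-3-phenylprop-2-en-1-one | COc1cc(O)c(C(=O)/C=C/c2ccccc2)c(O)c1
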